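| flask | starting material | capture agent | remark | time |
|---|---|---|---|---|
| ochre | 8.5 mM | 5.1 mM | run made earlier |  |
| teal | 13 mM | 5.1 mM | run made earlier |  |
| flask | 17 mM | 5.10 mM |  | 30 h |

| run | time / h | starting material / % | product / % | intermediate A / % | intermediate B / % | trapped intermediate / % |
|---|---|---|---|---|---|---|
| ochre | 1.33 | 97 | 4 | 4 | 0 | 0 |
| ochre | 2.50 | 92 | 3 | 1 | 2 | 0 |
| ochre | 4.00 | 86 | 9 | 4 | 1 | 0 |
| ochre | 6.00 | 83 | 9 | 7 | 0 | 0 |
| ochre | 10.0 | 74 | 14 | 9 | 3 | 0 |
| ochre | 20.0 | 55 | 22 | 16 | 1 | 0 |
| teal | 1.33 | 95 | 1 | 2 | 0 | 2 |
| teal | 2.50 | 95 | 5 | 2 | 1 | 0 |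
| teal | 4.00 | 88 | 6 | 6 | 2 | 0 |
| teal | 6.00 | 81 | 8 | 8 | 0 | 0 |
| teal | 10.0 | 77 | 16 | 8 | 3 | 0 |
| teal | 20.0 | 57 | 21 | 13 | 4 | 1 |

(standard deviation of a reading: 1.5 percentage points)

- what may be going on: intermediate A <-> intermediate B; starting material -> product; capture agent + intermediate B -> trapped intermediate; starting material -> intermediate A

* the species in which most of what was charged as starting material, at 30 h sits (trapped intermediate / starting material / intermediate A / product / intermediate B)
* the largest share itself, whichever of these holds it, in percent of the starting material charged

The easy step is the loss of starting material. At 20.0 h the ochre run shows 55% left and the teal run 57%, though teal was charged with more. That gap of 2 percentage points stands against a scatter of 1.5 points, so we take the loss as first order and let the flask at 17 mM follow the same curve. Product, ahead of intermediate A at that hour in both runs, is the rival. We ask when it takes the lead, reading the decay constant k and the selectivity f, product formed per starting material used, at that same hour: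

k = 0.0290 h⁻¹

f = 48.9%

Setting c(product) equal to c(starting material) gives:

t× = ln((1 + f)/f)/k = 38.4 h

This crossing time, the hour at which the share of product reaches that of starting material, lies later than the 30 h asked. Turned round, with k held, a crossing by 30 h needs a selectivity of 72.1%, more than the 48.9% read. So we commit to starting material in the flask, at 41.9%.

The forecast also gives starting material at 42%: “Starting material therefore still holds the largest share”.

The flask gives starting material at 41.9%, the largest share.

    intermediate A ⇌ intermediate B (K = 0.500, k = 0.0400 h⁻¹)
    starting material → product (k = 0.0150 h⁻¹)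
    capture agent + intermediate B → trapped intermediate (k = 6.90 M⁻¹ h⁻¹)
    starting material → intermediate A (k = 0.0140 h⁻¹)

Product in the flask stands 12 points behind, at 30.1%. The flask was read at 78.1% of 38.4 h. The same flask read at 3.0 d lies past the crossing time, and there product holds 45.3% against 12.4% of starting material.

The runs were computed with made-up constants; the scatter is artificial.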